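**Retrosynthetic overview**

1. Target ⇐ 3,4-cis γ-iodo ketone (silver-assisted hydrolysis through a cis-fused hemiketal) ⇐ 1-aroyl-3-oxabicyclo[3.1.0]hexane (iodide opens the cyclopropane at its CH2).
2. Cyclopropyl ketone ⇐ oxygen-tethered 1,6-enyne: gold-catalysed alkyne oxidation/cyclopropanation closes the oxolane and the cyclopropane together and installs the C=O.
3. Enyne ⇐ 3,4-dimethoxycinnamyl carbonate + 3-arylpropargyl alcohol by iridium-catalysed asymmetric allylic etherification (sets the ArCH–O centre).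
4. Building blocks ⇐ 5-iodo-1,2,3-trimethoxybenzene + propargyl alcohol (Sonogashira), and 3,4-dimethoxycinnamyl alcohol.
5. Ring order: oxolane and cyclopropane at once; cyclopropane opened; a second (hemiketal) oxolane forms transiently and opens to the target.

Assumption: the iridium catalyst made from the (Sa,Sc,Sc) phosphoramidite is taken to give the (S) ether 6; if the sense proves opposite, the (Ra,Rc,Rc) ligand is used.

Locants used below: oxolane O1, C2 (CH2), C3 (CH–C(=O)Ar), C4 (CH–CH2OH), C5 (CH–aryl). The target is (3R,4R,5S), with 3,4-cis and 4,5-trans substituents.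

**Route**

Step 1
Reactants: 1 5-iodo-1,2,3-trimethoxybenzene; 2 prop-2-yn-1-ol
Product: 3 3-(3,4,5-trimethoxyphenyl)prop-2-yn-1-ol
Conditions: PdCl2(PPh3)2 (2 mol%), CuI (4 mol%), Et3N, THF, rt to 50 °C
Reagents that add atoms: none
Why: Sonogashira coupling of an aryl iodide with a terminal alkyne tolerates the free alcohol and creates no stereocentre.

Step 2
Reactants: 4 (E)-3-(3,4-dimethoxyphenyl)prop-2-en-1-ol
Product: 5 tert-butyl (E)-3-(3,4-dimethoxyphenyl)prop-2-en-1-yl carbonate
Conditions: Boc2O (1.3 equiv), 4-(dimethylamino)pyridine (10 mol%), CH2Cl2, 0 °C to rt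
Reagents that add atoms: di-tert-butyl dicarbonate, CC(C)(C)OC(=O)OC(=O)OC(C)(C)C
Why: Nucleophile-catalysed O-acylation gives the allylic carbonate whose leaving group later releases only CO2 and non-nucleophilic tert-butoxide; the alkene geometry is untouched.

Step 3
Reactants: 5 tert-butyl (E)-3-(3,4-dimethoxyphenyl)prop-2-en-1-yl carbonate; 3 3-(3,4,5-trimethoxyphenyl)prop-2-yn-1-ol
Product: 6 5-{3-[(1S)-1-(3,4-dimethoxyphenyl)prop-2-en-1-yloxy]prop-1-yn-1-yl}-1,2,3-trimethoxybenzene
Conditions: [Ir(1,5-cyclooctadiene)Cl]2 (2 mol%), (Sa,Sc,Sc)-O,O'-(1,1'-binaphthyl-2,2'-diyl)-N,N-bis(1-phenylethyl)phosphoramidite (4 mol%, pre-activated with n-PrNH2), K3PO4 (1 equiv), THF, rt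
Reagents that add atoms: none
Why: Iridium-catalysed asymmetric allylic etherification (Hartwig-type cyclometalated iridium–phosphoramidite catalyst) ionises the linear carbonate to a π-allyl complex that the alkoxide attacks at the aryl-bearing terminus, giving the branched ether with the ligand setting the (S) C–O centre that becomes C5.

Step 4
Reactants: 6 5-{3-[(1S)-1-(3,4-dimethoxyphenyl)prop-2-en-1-yloxy]prop-1-yn-1-yl}-1,2,3-trimethoxybenzene
Product: 7 [(1S,4S,5S)-4-(3,4-dimethoxyphenyl)-3-oxabicyclo[3.1.0]hexan-1-yl](3,4,5-trimethoxyphenyl)methanone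
Conditions: [1,3-bis(2,6-diisopropylphenyl)imidazol-2-ylidene]AuCl (5 mol%), AgN(SO2CF3)2 (5 mol%), 3,5-dichloropyridine N-oxide (1.5 equiv, slow addition), 4 Å MS, 1,2-dichloroethane, 0 °C to rt
Reagents that add atoms: 3,5-dichloropyridine N-oxide, [O-][n+]1cc(Cl)cc(Cl)c1
Why: Gold-catalysed alkyne oxidation/intramolecular cyclopropanation of a 1,6-enyne: the N-oxide attacks the activated alkyne at the aryl-bearing carbon (aryl-stabilised and remote from the propargylic oxygen), N–O cleavage leaves an α-oxo gold carbene on the other carbon, and this adds across the tethered vinyl group to close the oxolane and the cyclopropane at once; allylic 1,3-strain (C–H of the stereocentre eclipsing the vinyl group, aryl turned away) places the aryl trans to the cyclopropane CH2 and so fixes the future C4.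

Step 5
Reactants: 7 [(1S,4S,5S)-4-(3,4-dimethoxyphenyl)-3-oxabicyclo[3.1.0]hexan-1-yl](3,4,5-trimethoxyphenyl)methanone
Product: 9 [(3R,4S,5S)-5-(3,4-dimethoxyphenyl)-4-(iodomethyl)oxolan-3-yl](3,4,5-trimethoxyphenyl)methanone, via silyl enol ether 8 (not isolated)
Conditions: Me3SiI (1.1 equiv), 2,6-dimethylpyridine (0.2 equiv), CH2Cl2, −78 to −40 °C; then 1 M aq. citric acid, THF, 0 °C
Reagents that add atoms: iodotrimethylsilane, C[Si](C)(C)I
Why: Homo-conjugate (homo-Michael) opening of a cyclopropyl ketone with iodotrimethylsilane: O-silylation activates the ketone and iodide attacks the unhindered cyclopropane CH2 in an SN2 manner, cleaving the bond to the ketone-bearing carbon while the oxolane stays closed; acid hydrolysis of the silyl enol ether then protonates C3 on the face away from the neighbouring CH2I group, giving the 3,4-cis iodo ketone.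

Step 6
Reactants: 9 [(3R,4S,5S)-5-(3,4-dimethoxyphenyl)-4-(iodomethyl)oxolan-3-yl](3,4,5-trimethoxyphenyl)methanone
Product: 11 [(3R,4R,5S)-5-(3,4-dimethoxyphenyl)-4-(hydroxymethyl)oxolan-3-yl](3,4,5-trimethoxyphenyl)methanone, via bicyclic hemiketal 10 (not isolated)
Conditions: AgOSO2CF3 (1.3 equiv), NaHCO3 (2 equiv), acetone–H2O (4:1), 0 °C to rt, dark
Reagents that add atoms: water, O
Why: Silver-assisted hydrolysis with neighbouring-group participation: as iodide leaves, the cis ketone oxygen closes a five-membered oxocarbenium ion, water adds to give the cis-fused hemiketal, and ring–chain tautomerism opens it to the hydroxy ketone; no stereocentre is touched and only the 3,4-cis isomer can use this pathway.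

**Compound list**

1 | 5-iodo-1,2,3-trimethoxybenzene | COc1cc(I)cc(OC)c1OC | starting material
2 | prop-2-yn-1-ol | C#CCO | starting material
3 | 3-(3,4,5-trimethoxyphenyl)prop-2-yn-1-ol | COc1cc(C#CCO)cc(OC)c1OC | intermediate
4 | (E)-3-(3,4-dimethoxyphenyl)prop-2-en-1-ol | COc1ccc(/C=C/CO)cc1OC | starting material
5 | tert-butyl (E)-3-(3,4-dimethoxyphenyl)prop-2-en-1-yl carbonate | COc1ccc(/C=C/COC(=O)OC(C)(C)C)cc1OC | intermediate
6 | 5-{3-[(1S)-1-(3,4-dimethoxyphenyl)prop-2-en-1-yloxy]prop-1-yn-1-yl}-1,2,3-trimethoxybenzene | C=C[C@H](OCC#Cc1cc(OC)c(OC)c(OC)c1)c1ccc(OC)c(OC)c1 | intermediate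
7 | [(1S,4S,5S)-4-(3,4-dimethoxyphenyl)-3-oxabicyclo[3.1.0]hexan-1-yl](3,4,5-trimethoxyphenyl)methanone (aryl trans to the cyclopropane CH2) | COc1ccc([C@H]2OC[C@]3(C(=O)c4cc(OC)c(OC)c(OC)c4)C[C@H]23)cc1OC | intermediate
8 | {[(4S,5S)-5-(3,4-dimethoxyphenyl)-4-(iodomethyl)oxolan-3-ylidene](3,4,5-trimethoxyphenyl)methoxy}trimethylsilane (enol ether geometry not defined) | COc1ccc([C@H]2OCC(=C(O[Si](C)(C)C)c3cc(OC)c(OC)c(OC)c3)[C@@H]2CI)cc1OC | intermediate
9 | [(3R,4S,5S)-5-(3,4-dimethoxyphenyl)-4-(iodomethyl)oxolan-3-yl](3,4,5-trimethoxyphenyl)methanone | COc1ccc([C@H]2OC[C@H](C(=O)c3cc(OC)c(OC)c(OC)c3)[C@@H]2CI)cc1OC | intermediate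
10 | (3aR,4S,6aR)-4-(3,4-dimethoxyphenyl)-1-(3,4,5-trimethoxyphenyl)tetrahydro-1H,3H-furo[3,4-c]furan-1-ol (both C1 epimers) | COc1ccc([C@H]2OC[C@H]3[C@@H]2COC3(O)c4cc(OC)c(OC)c(OC)c4)cc1OC | intermediate
11 | [(3R,4R,5S)-5-(3,4-dimethoxyphenyl)-4-(hydroxymethyl)oxolan-3-yl](3,4,5-trimethoxyphenyl)methanone | COc1ccc([C@H]2OC[C@H](C(=O)c3cc(OC)c(OC)c(OC)c3)[C@@H]2CO)cc1OC | target

**Step count**

Total steps: 6. Longest linear sequence: 5 steps (4 → 5 → 6 → 7 → 9 → 11; the branch from 1 is equally long).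

**Steps most likely to fail, with fallbacks**

Step 3 (etherification with a functionalised propargylic alcohol; ee and branched selectivity on an electron-rich cinnamyl system). The fallback sets out from 5 and 3 and comes back at 6. Carbonate 5 is coupled under the same iridium catalyst with Et3SiOK as a hydroxide surrogate to give triethyl{[(1S)-1-(3,4-dimethoxyphenyl)prop-2-en-1-yl]oxy}silane F1. n-Bu4NF then frees (1S)-1-(3,4-dimethoxyphenyl)prop-2-en-1-ol F2. Separately, 3 is converted with MeSO2Cl/Et3N into 3-(3,4,5-trimethoxyphenyl)prop-2-yn-1-yl methanesulfonate F3. Williamson etherification of the sodium alkoxide of F2 (NaH, THF, 0 °C) with F3 gives 6. The asymmetric step then uses a small, well-behaved oxygen nucleophile and the C–O bond to the propargyl unit is made by plain SN2.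

Step 4 (the α-oxo gold carbene may instead undergo 1,2-hydride shift from the OCH2 group or attack the dimethoxyphenyl ring, and the diastereoselectivity rests on substrate control). The fallback sets out from 5, 2 and 1 and comes back at 7; it installs the aroyl group after the bicycle is built.

- Carbonate 5 and prop-2-yn-1-ol 2 give, under the step 3 conditions, 4-[(1S)-1-(prop-2-yn-1-yloxy)prop-2-en-1-yl]-1,2-dimethoxybenzene F4.
- The same cationic gold catalyst with diphenyl sulfoxide (2 equiv, CH2Cl2, rt) first cycloisomerises this terminal enyne and then oxidises the cyclopropyl gold carbene, so no α-oxo carbene is formed. This gives (1S,4S,5S)-4-(3,4-dimethoxyphenyl)-3-oxabicyclo[3.1.0]hexane-1-carbaldehyde F5.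
- Iodide 1 is converted with i-PrMgCl·LiCl (THF, −20 °C) into (3,4,5-trimethoxyphenyl)magnesium chloride F6.
- F6 adds to F5 to give [(1S,4S,5S)-4-(3,4-dimethoxyphenyl)-3-oxabicyclo[3.1.0]hexan-1-yl](3,4,5-trimethoxyphenyl)methanol F7 as a carbinol mixture.
- Dess–Martin periodinane oxidises F7 to 7.

Step 5 (iodotrimethylsilane may also cleave the electron-rich benzylic C–O bond of the oxolane; any 3,4-trans iodo ketone from the protonation is carried into step 6 and removed there by chromatography). The fallback sets out from 7 and comes back at 11, bypassing 9. Zerovalent nickel inserts into the less hindered cyclopropane C–C bond and the ring is borylated: Ni(1,5-cyclooctadiene)2 (10 mol%), 1,3-dimesitylimidazolium chloride/KOt-Bu (10 mol%), bis(pinacolato)diboron (1.2 equiv), toluene–MeOH, 50 °C. This gives [(3R,4S,5S)-5-(3,4-dimethoxyphenyl)-4-[(4,4,5,5-tetramethyl-1,3,2-dioxaborolan-2-yl)methyl]oxolan-3-yl](3,4,5-trimethoxyphenyl)methanone F8. Oxidation of the C–B bond with NaBO3·4H2O in THF–H2O at rt gives 11. No Lewis or Brønsted acid is used; C3 is then set by protonation of the boron enolate anti to the CH2B group, and the epimer, if formed, is separated.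

**Further compounds**

F1 | step 3 | triethyl{[(1S)-1-(3,4-dimethoxyphenyl)prop-2-en-1-yl]oxy}silane | C=C[C@H](O[Si](CC)(CC)CC)c1ccc(OC)c(OC)c1
F2 | step 3 | (1S)-1-(3,4-dimethoxyphenyl)prop-2-en-1-ol | C=C[C@H](O)c1ccc(OC)c(OC)c1
F3 | step 3 | 3-(3,4,5-trimethoxyphenyl)prop-2-yn-1-yl methanesulfonate | COc1cc(C#CCOS(C)(=O)=O)cc(OC)c1OC
F4 | step 4 | 4-[(1S)-1-(prop-2-yn-1-yloxy)prop-2-en-1-yl]-1,2-dimethoxybenzene | C=C[C@H](OCC#C)c1ccc(OC)c(OC)c1
F5 | step 4 | (1S,4S,5S)-4-(3,4-dimethoxyphenyl)-3-oxabicyclo[3.1.0]hexane-1-carbaldehyde | COc1ccc([C@H]2OC[C@]3(C=O)C[C@H]23)cc1OC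
F6 | step 4 | (3,4,5-trimethoxyphenyl)magnesium chloride | COc1cc([Mg]Cl)cc(OC)c1OC
F7 | step 4 | [(1S,4S,5S)-4-(3,4-dimethoxyphenyl)-3-oxabicyclo[3.1.0]hexan-1-yl](3,4,5-trimethoxyphenyl)methanol (carbinol epimers) | COc1ccc([C@H]2OC[C@]3(C(O)c4cc(OC)c(OC)c(OC)c4)C[C@H]23)cc1OC
F8 | step 5 | [(3R,4S,5S)-5-(3,4-dimethoxyphenyl)-4-[(4,4,5,5-tetramethyl-1,3,2-dioxaborolan-2-yl)methyl]oxolan-3-yl](3,4,5-trimethoxyphenyl)methanone | COc1ccc([C@H]2OC[C@H](C(=O)c3cc(OC)c(OC)c(OC)c3)[C@@H]2CB4OC(C)(C)C(C)(C)O4)cc1OC
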